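## Structural features

The target is a γ-butyrolactone (ring atoms O1, C2 carbonyl, C3, C4, C5) in which every sp3 ring carbon is substituted; the arm on C5 is numbered C1′–C10′ and is attached through C2′, and the arm on C3 is numbered C1″–C8″. C3 carries a (1E,3E)-2-methyldienyl arm that ends in a syn-aldol unit (C5″–OH, C6″–CH3, C7″ methyl ketone), C4 carries a methyl group, and C5 carries a (2E,4E)-dienyl arm joined through its trisubstituted carbon C2′ and ending at the methyl/butyl-branched centre C6′. The ring stereocentres (3S,4S,5S) are contiguous and all-trans, the 5″S,6″R pair is contiguous and syn, and 6′R stands alone. Because sp2 carbons separate these three groups, none can control another, which points to a convergent plan. The fragile sites are C3–H (α to the carbonyl and allylic, so base can epimerise it or move C1″=C2″ into conjugation), the dienylic C5–O1 bond (SN2′, ionisation), the C5″ carbinol (dienylic and β to a ketone: ionisation, dehydration, retro-aldol), the enolisable C6″, and both dienes. The real difficulty is the C3–C1″ bond, a stereodefined C(sp3)–C(sp2) bond α to a lactone that no SN2 alkylation can make, together with the release of the hydroxy ketone at the end. The key step uses the fact that the unsaturated precursor O1–C2(=O)–C3=C4–C5 is flat with C5 as its only stereocentre. Since C5/C4 and C4/C3 are both trans in the target, the C5 arm can send a methyl group to the opposite face of C4 and that methyl can send the alkenyl group to the opposite face of C3; trans,trans is also the thermodynamic arrangement.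

## Logic of the disconnections

28 ⇒ 27. Only heteroatom bonds are cut: the O–Si bond at C5″ and the two ketal C–O bonds at C7″. The hydroxy ketone is the most sensitive part of 28, so it is kept masked until the last step. The skeleton does not change, but all basic and organometallic chemistry can then be run on a masked substrate. The forward step must be a single operation at about pH 2–3 and room temperature, which dictates acid-labile groups of matched lability.

27 ⇒ 12 + 24 (+ a methyl nucleophile). The bonds C4–CH3 and C3–C1″ are cut. They sit on neighbouring carbons of an enoate, so adding the methyl group at C4 creates exactly the enolate that is needed at C3. 27, with six stereocentres, falls into two fragments of similar size with two stereocentres each, and the ring triad is reduced to the single centre C5 of 12. The forward step needs anti 1,4-addition without SN2′ opening, an enolate coupling with an sp2 electrophile (hence palladium) with retention of the E geometry, and no migration of the new double bond.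

12 ⇒ 10 ⇒ 7 + 8. The acyl–oxygen bond O1–C2 is cut, then the bond between the carbinol carbon and the alkyne carbon. A Z-γ-hydroxy enoate closes by itself, and the carbinol can come from an aldehyde and a three-carbon alkyne by catalytic asymmetric addition. The only ring stereocentre that is not relayed is then set by a catalyst. The forward steps need enantioface control on a conjugated dienal and a cis semi-reduction that spares the diene.

7 ⇒ 6 ⇒ 5 ⇒ 3 ⇒ 1. The C2′=C3′ and C4′=C5′ double bonds are cut in turn, then the CH2–CH2 bond that joins the propyl end to the stereogenic carbon's methylene. Stabilised ylides give E alkenes reliably, and the branched centre is bought rather than made. The chain is reduced to the chiral-pool compound 1. The α-stereogenic aldehyde 4 must not epimerise, so it is made and consumed in one flask, and the sp3–sp3 coupling must tolerate an alkoxide.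

24 ⇒ 23 ⇒ 22 ⇒ 21 ⇒ 20. The ketal C–O bonds, the C7″–C8″ bond (methyl onto an acyl group), the O–Si bond and the acyl–nitrogen bonds are cut. The methyl ketone is thereby traced to the carboxyl oxidation level of a propionate aldol adduct. Ketone formation must stop after one addition, and ketalisation must not eliminate the β-silyloxy group or epimerise C6″.

20 ⇒ 18 + 17. The C5″–C6″ aldol bond is cut. The syn-propionate pattern is the signature of an auxiliary-controlled boron aldol, and both centres arise in one step from an achiral aldehyde. The forward step needs a Z enolate, a closed transition state and 1,2-addition to an enal.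

17 ⇒ 16 ⇒ 15 ⇒ 13. The C3″=C4″ double bond and the C–Br bond are cut. This leads to a commercial enal, and the alkenyl bromide geometry is fixed at the start, where it is thermodynamically controlled.

## Other disconnections considered

Alternative 1: The ring bonds C3–C4 and C5–O1 are cut, so the lactone is built from a two-carbon ketene and a vinyl sulfoxide.
- Forward step: (R,E)-1-propenyl p-tolyl sulfoxide A1 would be O-acylated by dichloroketene A2, which is made in the flask from its acid chloride precursor with Zn/Cu couple. A [3,3] shift would join the dichlorinated carbon of A2 to the β-carbon of A1 and pass the sulfur configuration of A1 to C4, and the carboxylate would close onto the thionium carbon to give lactone A3.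
- In its favour: one operation gives the ring, two bonds and C4 from the very cheap materials A1 and A2, without a transition-metal catalyst. On these points it is better than the chosen plan. The concerted chirality transfer to C4 is at least the equal of cuprate anti-addition for that one centre.
- Against it here: A3 has neither side chain. C3 is a CCl2 group, and C5 is at the thioacetal level. The chlorines must be removed. The C5–S bond must be exchanged for the C5–C2′ bond, which in practice means ring opening to an aldehyde, addition of a dienyl organometallic under 1,2-induction from C4 only, and relactonisation. C3 must then still be alkenylated, which is the same sp3–sp2 problem as in the chosen plan.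
- Comparison: structurally the alternative fixes C4 first and derives C5 from it through an acyclic addition, which is less dependable than the relay C5 → C4 → C3 on a flat ring. In step count it needs at least five more operations after A3, against one in the chosen plan.

Alternative 2: Inside the C3 arm, the bond between the future ketone carbon C7″ and C6″ and the C5″–O bond are cut by a dipolar cycloaddition. The isoxazoline then serves as a masked syn-aldol.
- Forward step: the magnesium alkoxide of (S,Z)-1-(tert-butyldimethylsilyloxy)pent-3-en-2-ol A4, formed with EtMgBr, would bind acetonitrile oxide A5 and steer it to one alkene face with fixed regiochemistry. The Z geometry of A4 becomes the cis-4,5 relationship of isoxazoline A6, which corresponds to the syn aldol.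
- Correction of a descriptor: in A6 the side-chain carbinol is R by the sequence rules, although it is spatially the unchanged S centre of A4, because the ring carbon outranks CH2OSi.
- In its favour: one robust heterocycle masks both the hydroxyl and the ketone, is inert to cuprates, enolates and palladium, and is opened by near-neutral N–O reduction. On protecting-group economy and on mildness of the last step this is better than the chosen plan, and no auxiliary has to be attached and removed.
- Against it here: A6 still has to be desilylated, cleaved to a 5-formyl isoxazoline (an epimerisable aldehyde, at the cost of the carbinol centre of A4) and olefinated twice to reach a bromodiene. A4 needs its own asymmetric synthesis, and the dipole A5 dimerises readily, so it has to be generated slowly in the flask. The final N–O reduction must spare two dienes and a lactone. The plan says nothing about the lactone, so the same coupling would still be needed.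
- Comparison: both plans set the same two stereocentres, one by substrate-directed cycloaddition and one by an auxiliary aldol. The two are about equal in reliability, the aldol being the better established with enals. The step count to the bromide would be equal or slightly higher.

Alternative 3: C2–C3 and C2–O1 are cut, so C2 comes from carbon monoxide A8 and the ring is closed last.
- Forward step: the open-chain C3 methyl carbonate with a free C5 hydroxyl A7 would be ionised by zerovalent palladium (Pd2(dba)3 with triphenylphosphine). A8 would insert at the C3 terminus, and the C5 alkoxide would capture the acyl palladium to give the silyl ether A9 of the target.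
- In its favour: the ring and its carbonyl arrive in one neutral step from a gas. The ketone can stay free, so only one silyl ether has to be removed, which is better than the chosen plan on protecting groups. The configuration at C3 need not be controlled in A7, since the allyl complex and the product can both settle to trans, which makes it the equal of the chosen plan at that centre.
- Against it here: A7 is a chain with all six stereocentres, including an acyclic C3/C4/C5 triad and two allylic alcohols that must be told apart. The allyl complex extends over the diene and has three electrophilic positions (C3, C2″, C4″). Direct attack of the C5 oxygen to give a cyclic ether, and β-hydride elimination to a triene, would compete with insertion of A8.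
- Comparison: the chosen plan creates the ring stereocentres on a ring, whereas the alternative needs them on a chain. Both key steps are palladium-catalysed, but the chosen one bonds a nucleophilic carbon with no regiochemical choice. The key steps are equally short, but the precursor of the alternative is clearly longer.

Key step: step 15

Remarks and assumptions on the chemistry:
- Stereochemical check: butenolide 12 is 5S, bromide 24 is 5S,6R, and 27 and 28 are 3S,4S,5S,5″S,6″R,6′R. The 4R alcohol 10 becomes 5S in 12 only because the neighbour priorities change.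
- Choice of 1: a Roche-ester entry to the 6′R centre by the usual order (ester carbon reduced and extended to the butyl chain) would need the (S)-ester. The (R)-ester fits only if its hydroxymethyl carbon becomes the chain, and that needs a displacement β to an ester, where elimination and re-addition would racemise. Bromo alcohol 1 avoids the question and saves four steps.
- Design of 24: a triethylsilyl ether and a dimethyl ketal are used. A tert-butyldimethylsilyl ether with a dioxolane would need acid strong enough to endanger the dienylic carbinol. The chosen pair falls in dilute acetic acid, and early loss of the ketal after the coupling is harmless.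
- Assumption: (S,S)-ProPhenol is taken to deliver the alkynylzinc to the face of 7 that gives 4R; if the sense is the opposite, the (R,R)-ligand is used with no other change.
- Assumption: 26 is drawn O-bound; a C-bound form would lead to the same product.

## Steps

Step 1
Reactants: 1 (S)-3-bromo-2-methylpropan-1-ol
Product: 3 (R)-2-methylhexan-1-ol, via magnesium alkoxide 2 (not isolated)
Conditions: n-PrMgCl (3.0 equiv), Li2CuCl4 (3 mol %), NMP (4 equiv), THF, −20 → 20 °C; aq NH4Cl
Reagents that add atoms: n-propylmagnesium chloride, CCC[Mg]Cl
Why: Copper-catalysed Kochi-type sp3–sp3 coupling of a Grignard reagent with a primary bromide, run on the magnesium alkoxide so that no protecting group is needed. The stereocentre is not touched; its descriptor changes from S to R only because the bromomethyl arm becomes the butyl chain.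

Step 2
Reactants: 3 (R)-2-methylhexan-1-ol
Product: 5 (R,E)-N-methoxy-N,4-dimethyloct-2-enamide, via aldehyde 4 (not isolated)
Conditions: TEMPO (10 mol %), PhI(OAc)2 (1.1 equiv), CH2Cl2, 23 °C; then Ph3P=CHC(O)N(OMe)Me (1.5 equiv), 23 → 40 °C
Reagents that add atoms: N-methoxy-N-methyl-2-(triphenylphosphoranylidene)acetamide, CON(C)C(=O)C=P(c1ccccc1)(c1ccccc1)c1ccccc1
Why: Nitroxyl-catalysed oxidation gives the aldehyde without base, and the stabilised amide ylide (Wittig reaction) traps it in the same flask with high E selectivity. The volatile, epimerisable aldehyde 4 is therefore never handled.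

Step 3
Reactants: 5 (R,E)-N-methoxy-N,4-dimethyloct-2-enamide
Product: 6 (R,E)-4-methyloct-2-enal
Conditions: i-Bu2AlH (1.3 equiv), THF, −78 °C; aq potassium sodium tartrate
Reagents that add atoms: none
Why: Hydride reduction of a Weinreb amide stops at the aldehyde because the chelated tetrahedral aluminium adduct survives until work-up; at −78 °C the enamide is reduced 1,2 only.

Step 4
Reactants: 6 (R,E)-4-methyloct-2-enal
Product: 7 (2E,4E,6R)-2,6-dimethyldeca-2,4-dienal
Conditions: Ph3P=C(Me)CHO (1.5 equiv), toluene, 85 °C
Reagents that add atoms: 2-(triphenylphosphoranylidene)propanal, CC(C=O)=P(c1ccccc1)(c1ccccc1)c1ccccc1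
Why: Wittig reaction of a stabilised formyl ylide with an enal gives the E trisubstituted alkene; the α-branched dienal product is too unreactive to add a second ylide, and the neutral medium leaves C6′ alone.

Step 5
Reactants: 7 (2E,4E,6R)-2,6-dimethyldeca-2,4-dienal; 8 methyl propiolate
Product: 10 methyl (4R,5E,7E,9R)-4-hydroxy-5,9-dimethyltrideca-5,7-dien-2-ynoate, via alkynylzinc 9 (not isolated)
Conditions: 8 (2.8 equiv), Me2Zn (3.0 equiv), (S,S)-ProPhenol (20 mol %), Ph3P=O (40 mol %), toluene, 4 °C; then 7; aq NH4Cl
Reagents that add atoms: none
Why: Dinuclear zinc–ProPhenol catalysed alkynylation of an aldehyde; α,β-unsaturated aldehydes are the established substrate class for this addition. The chiral dizinc pocket binds the aldehyde and delivers the alkynyl group to one enantioface, so C4 is set by the catalyst; the remote 9R centre has no say.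

Step 6
Reactants: 10 methyl (4R,5E,7E,9R)-4-hydroxy-5,9-dimethyltrideca-5,7-dien-2-ynoate
Product: 12 (S)-5-[(2E,4E,6R)-6-methyldeca-2,4-dien-2-yl]furan-2(5H)-one, via Z-hydroxy enoate 11 (not isolated)
Conditions: H2 (1 atm), Pd/CaCO3 poisoned with Pb(OAc)2 (Lindlar catalyst), quinoline, EtOAc, 23 °C; filter; PPTS (5 mol %), CH2Cl2, 23 °C
Reagents that add atoms: none
Why: Lindlar semihydrogenation adds hydrogen cis to the electron-poor alkyne faster than to the substituted diene. The Z-γ-hydroxy enoate then lactonises by intramolecular transesterification; the carbinol centre is untouched and becomes C5.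

Step 7
Reactants: 13 methacrolein
Product: 15 (E)-3-bromo-2-methylprop-2-enal, via dibromide 14 (not isolated)
Conditions: Br2 (1.0 equiv), CH2Cl2, −78 → 0 °C; then Et3N (1.3 equiv), 0 → 23 °C
Reagents that add atoms: bromine, BrBr
Why: Bromine addition to the alkene followed by amine-induced dehydrobromination (loss of the tertiary α-bromide with a C3 proton) gives the conjugated β-bromo enal; the E isomer, with Br trans to CHO, is the favoured one.

Step 8
Reactants: 15 (E)-3-bromo-2-methylprop-2-enal
Product: 16 (2E,4E)-5-bromo-N-methoxy-N,4-dimethylpenta-2,4-dienamide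
Conditions: Ph3P=CHC(O)N(OMe)Me (1.2 equiv), CH2Cl2, 23 °C
Reagents that add atoms: N-methoxy-N-methyl-2-(triphenylphosphoranylidene)acetamide, CON(C)C(=O)C=P(c1ccccc1)(c1ccccc1)c1ccccc1
Why: E-selective Wittig reaction of a stabilised ylide; the neutral ylide avoids the addition–elimination at the β-bromo enal that basic phosphonate conditions could cause.

Step 9
Reactants: 16 (2E,4E)-5-bromo-N-methoxy-N,4-dimethylpenta-2,4-dienamide
Product: 17 (2E,4E)-5-bromo-4-methylpenta-2,4-dienal
Conditions: i-Bu2AlH (1.2 equiv), THF, −78 °C; aq potassium sodium tartrate
Reagents that add atoms: none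
Why: Weinreb amide reduction to the aldehyde through the stable chelate; the alkenyl bromide is inert to the hydride at −78 °C.

Step 10
Reactants: 18 (R)-4-benzyl-3-propionyloxazolidin-2-one; 17 (2E,4E)-5-bromo-4-methylpenta-2,4-dienal
Product: 20 (R)-4-benzyl-3-[(2R,3S,4E,6E)-7-bromo-3-hydroxy-2,6-dimethylhepta-4,6-dienoyl]oxazolidin-2-one, via boron enolate 19 (not isolated)
Conditions: n-Bu2BOTf (1.2 equiv), Et3N (1.4 equiv), CH2Cl2, −78 → 0 °C; 17, −78 → 0 °C; pH 7 buffer, MeOH, 30 % H2O2, 0 °C
Reagents that add atoms: none
Why: Evans syn-aldol reaction: soft enolisation gives the Z boron enolate, which reacts through a closed chair (Zimmerman–Traxler) transition state with the auxiliary carbonyl turned away, so the aldehyde meets the enolate face remote from the benzyl group. This sets C2 (R) and C3 (S) syn in one step; enals add 1,2 under these conditions.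

Step 11
Reactants: 20 (R)-4-benzyl-3-[(2R,3S,4E,6E)-7-bromo-3-hydroxy-2,6-dimethylhepta-4,6-dienoyl]oxazolidin-2-one
Product: 21 (2R,3S,4E,6E)-7-bromo-3-hydroxy-N-methoxy-N,2,6-trimethylhepta-4,6-dienamide
Conditions: MeNH(OMe)·HCl (3 equiv), AlMe3 (3 equiv), CH2Cl2, −20 → 0 °C
Reagents that add atoms: N,O-dimethylhydroxylamine hydrochloride, CNOC.Cl
Why: Aluminium amide transamination of the aldol imide; the free β-hydroxyl binds aluminium and directs attack to the exocyclic carbonyl, so the auxiliary is released intact and C2 is not epimerised.

Step 12
Reactants: 21 (2R,3S,4E,6E)-7-bromo-3-hydroxy-N-methoxy-N,2,6-trimethylhepta-4,6-dienamide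
Product: 22 (2R,3S,4E,6E)-7-bromo-N-methoxy-N,2,6-trimethyl-3-(triethylsilyloxy)hepta-4,6-dienamide
Conditions: Et3SiCl (1.3 equiv), imidazole (2.5 equiv), CH2Cl2, 0 → 23 °C
Reagents that add atoms: chlorotriethylsilane, CC[Si](Cl)(CC)CC
Why: Standard silylation of a secondary alcohol; the triethylsilyl ether survives the organometallic and Lewis-acidic steps ahead but falls in dilute acetic acid at the end.

Step 13
Reactants: 22 (2R,3S,4E,6E)-7-bromo-N-methoxy-N,2,6-trimethyl-3-(triethylsilyloxy)hepta-4,6-dienamide
Product: 23 (3R,4S,5E,7E)-8-bromo-3,7-dimethyl-4-(triethylsilyloxy)octa-5,7-dien-2-one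
Conditions: MeMgBr (2.5 equiv), THF, −20 → 0 °C; aq NH4Cl
Reagents that add atoms: methylmagnesium bromide, C[Mg]Br
Why: Grignard addition to a Weinreb amide stops at the ketone because the magnesium chelate collapses only on work-up; the silyl ether blocks retro-aldol cleavage, and the ketone is never exposed to the basic reagent, so C3 keeps its configuration.

Step 14
Reactants: 23 (3R,4S,5E,7E)-8-bromo-3,7-dimethyl-4-(triethylsilyloxy)octa-5,7-dien-2-one
Product: 24 (1E,3E,5S,6R)-1-bromo-7,7-dimethoxy-2,6-dimethyl-5-(triethylsilyloxy)octa-1,3-diene
Conditions: MeOSiMe3 (4 equiv), Me3SiOTf (5 mol %), CH2Cl2, −78 → −40 °C; pyridine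
Reagents that add atoms: methoxytrimethylsilane, CO[Si](C)(C)C
Why: Noyori ketalisation with an alkoxysilane and catalytic silyl triflate is aprotic and runs at low temperature, so the β-silyloxy ketone should neither eliminate nor epimerise; formation of hexamethyldisiloxane drives it. The ketal removes the acidic, electrophilic ketone from the enolate coupling.

Step 15
Reactants: 12 (S)-5-[(2E,4E,6R)-6-methyldeca-2,4-dien-2-yl]furan-2(5H)-one; 24 (1E,3E,5S,6R)-1-bromo-7,7-dimethoxy-2,6-dimethyl-5-(triethylsilyloxy)octa-1,3-diene
Product: 27 (3S,4S,5S)-3-[(1E,3E,5S,6R)-7,7-dimethoxy-2,6-dimethyl-5-(triethylsilyloxy)octa-1,3-dien-1-yl]-4-methyl-5-[(2E,4E,6R)-6-methyldeca-2,4-dien-2-yl]dihydrofuran-2(3H)-one, via lithium enolate 25 (not isolated), via zinc enolate 26 (not isolated)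
Conditions: Me2CuLi (1.2 equiv, from MeLi and CuI), Et2O, −78 → −40 °C, 12 (1.15 equiv) added slowly; ZnCl2 (1.3 equiv), THF, −40 → 0 °C; cannula filtration onto 24 (1.0 equiv), Pd2(dba)3 (2.5 mol %), P(t-Bu)3 (10 mol %), THF, 23 °C; pH 7 buffer
Reagents that add atoms: lithium dimethylcuprate, [Li+].C[Cu-]C
Why: The cuprate forms a π-complex with the enoate, passes through a β-cuprio enolate of trivalent copper and delivers methyl to C4 by reductive elimination on the face opposite the C5 arm, giving lithium enolate 25. ZnCl2 turns 25 into the weakly basic zinc enolate 26, while the methylcopper left behind separates from ether as an insoluble polymer and is filtered off, so that it should not hand its methyl group to palladium. Zerovalent palladium carrying P(t-Bu)3 inserts into the alkenyl C–Br bond of 24 with retention of the E geometry, 26 transfers to palladium as a C-bound enolate, and reductive elimination forms C3–C1″. The closest known reactions are cuprate addition with enolate trapping on γ-substituted butenolides and the palladium-catalysed α-arylation and α-alkenylation of zinc ester enolates. No ring is closed. C4 is controlled by C5 (1,2-induction on the flat ring), and C3 is controlled by C4, because palladium and hence the alkenyl group enter anti to the new methyl; the all-trans product is also the more stable isomer. The step needs 1,4-addition to outrun SN2′ opening and γ-deprotonation, which the strained cis-enoate should secure because it reacts at −78 °C where the dienylic C5–O1 bond is inert, helped by adding 12 to an excess of cuprate. It also needs single alkenylation without migration of C1″=C2″, which the low basicity of 26 and the neutral quench should secure.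

Step 16
Reactants: 27 (3S,4S,5S)-3-[(1E,3E,5S,6R)-7,7-dimethoxy-2,6-dimethyl-5-(triethylsilyloxy)octa-1,3-dien-1-yl]-4-methyl-5-[(2E,4E,6R)-6-methyldeca-2,4-dien-2-yl]dihydrofuran-2(3H)-one
Product: 28 (3S,4S,5S)-3-[(1E,3E,5S,6R)-5-hydroxy-2,6-dimethyl-7-oxoocta-1,3-dien-1-yl]-4-methyl-5-[(2E,4E,6R)-6-methyldeca-2,4-dien-2-yl]dihydrofuran-2(3H)-one
Conditions: AcOH/THF/H2O (3:1:1), 23 °C
Reagents that add atoms: water, O
Why: Dilute aqueous acetic acid hydrolyses the acyclic dimethyl ketal through its oxocarbenium ion and solvolyses the triethylsilyl ether at room temperature. This acid is too weak to ionise the dienylic carbinol, dehydrate the β-hydroxy ketone or enolise C3 or C6″, so all six stereocentres should be carried through.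

## Compound list

1 | (S)-3-bromo-2-methylpropan-1-ol | BrC[C@@H](C)CO | starting material
2 | chloromagnesium (S)-3-bromo-2-methylpropan-1-olate | BrC[C@@H](C)CO[Mg]Cl | intermediate
3 | (R)-2-methylhexan-1-ol | CCCC[C@@H](C)CO | intermediate
4 | (R)-2-methylhexanal | CCCC[C@@H](C)C=O | intermediate
5 | (R,E)-N-methoxy-N,4-dimethyloct-2-enamide | CCCC[C@@H](C)/C=C/C(=O)N(C)OC | intermediate
6 | (R,E)-4-methyloct-2-enal | CCCC[C@@H](C)/C=C/C=O | intermediate
7 | (2E,4E,6R)-2,6-dimethyldeca-2,4-dienal | CCCC[C@@H](C)/C=C/C=C(\C)C=O | intermediate
8 | methyl propiolate | C#CC(=O)OC | starting material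
9 | methyl(3-methoxy-3-oxoprop-1-yn-1-yl)zinc | C[Zn]C#CC(=O)OC | intermediate
10 | methyl (4R,5E,7E,9R)-4-hydroxy-5,9-dimethyltrideca-5,7-dien-2-ynoate | CCCC[C@@H](C)/C=C/C=C(\C)[C@@H](O)C#CC(=O)OC | intermediate
11 | methyl (2Z,4S,5E,7E,9R)-4-hydroxy-5,9-dimethyltrideca-2,5,7-trienoate | CCCC[C@@H](C)/C=C/C=C(\C)[C@@H](O)/C=C\C(=O)OC | intermediate
12 | (S)-5-[(2E,4E,6R)-6-methyldeca-2,4-dien-2-yl]furan-2(5H)-one | CCCC[C@@H](C)/C=C/C=C(\C)[C@H]1OC(=O)C=C1 | intermediate
13 | methacrolein (2-methylprop-2-enal) | CC(=C)C=O | starting material
14 | 2,3-dibromo-2-methylpropanal (racemic) | CC(Br)(CBr)C=O | intermediate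
15 | (E)-3-bromo-2-methylprop-2-enal | O=C/C(C)=C/Br | intermediate
16 | (2E,4E)-5-bromo-N-methoxy-N,4-dimethylpenta-2,4-dienamide | CON(C)C(=O)/C=C/C(C)=C/Br | intermediate
17 | (2E,4E)-5-bromo-4-methylpenta-2,4-dienal | O=C/C=C/C(C)=C/Br | intermediate
18 | (R)-4-benzyl-3-propionyloxazolidin-2-one | CCC(=O)N1[C@H](Cc2ccccc2)COC1=O | starting material
19 | (R)-4-benzyl-3-[(Z)-1-(dibutylboranyloxy)prop-1-en-1-yl]oxazolidin-2-one | C/C=C(\OB(CCCC)CCCC)N1[C@H](Cc2ccccc2)COC1=O | intermediate
20 | (R)-4-benzyl-3-[(2R,3S,4E,6E)-7-bromo-3-hydroxy-2,6-dimethylhepta-4,6-dienoyl]oxazolidin-2-one | Br/C=C(C)/C=C/[C@H](O)[C@@H](C)C(=O)N1[C@H](Cc2ccccc2)COC1=O | intermediate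
21 | (2R,3S,4E,6E)-7-bromo-3-hydroxy-N-methoxy-N,2,6-trimethylhepta-4,6-dienamide | Br/C=C(C)/C=C/[C@H](O)[C@@H](C)C(=O)N(C)OC | intermediate
22 | (2R,3S,4E,6E)-7-bromo-N-methoxy-N,2,6-trimethyl-3-(triethylsilyloxy)hepta-4,6-dienamide | Br/C=C(C)/C=C/[C@H](O[Si](CC)(CC)CC)[C@@H](C)C(=O)N(C)OC | intermediate
23 | (3R,4S,5E,7E)-8-bromo-3,7-dimethyl-4-(triethylsilyloxy)octa-5,7-dien-2-one | Br/C=C(C)/C=C/[C@H](O[Si](CC)(CC)CC)[C@@H](C)C(C)=O | intermediate
24 | (1E,3E,5S,6R)-1-bromo-7,7-dimethoxy-2,6-dimethyl-5-(triethylsilyloxy)octa-1,3-diene | Br/C=C(C)/C=C/[C@H](O[Si](CC)(CC)CC)[C@@H](C)C(C)(OC)OC | intermediate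
25 | lithium (4S,5S)-4-methyl-5-[(2E,4E,6R)-6-methyldeca-2,4-dien-2-yl]-4,5-dihydrofuran-2-olate | [Li+].CCCC[C@@H](C)/C=C/C=C(\C)[C@H]1OC([O-])=C[C@@H]1C | intermediate
26 | chlorozinc (4S,5S)-4-methyl-5-[(2E,4E,6R)-6-methyldeca-2,4-dien-2-yl]-4,5-dihydrofuran-2-olate | CCCC[C@@H](C)/C=C/C=C(\C)[C@H]1OC(O[Zn]Cl)=C[C@@H]1C | intermediate
27 | (3S,4S,5S)-3-[(1E,3E,5S,6R)-7,7-dimethoxy-2,6-dimethyl-5-(triethylsilyloxy)octa-1,3-dien-1-yl]-4-methyl-5-[(2E,4E,6R)-6-methyldeca-2,4-dien-2-yl]dihydrofuran-2(3H)-one | CCCC[C@@H](C)/C=C/C=C(\C)[C@H]1OC(=O)[C@@H](/C=C(C)/C=C/[C@H](O[Si](CC)(CC)CC)[C@@H](C)C(C)(OC)OC)[C@@H]1C | intermediate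
28 | (3S,4S,5S)-3-[(1E,3E,5S,6R)-5-hydroxy-2,6-dimethyl-7-oxoocta-1,3-dien-1-yl]-4-methyl-5-[(2E,4E,6R)-6-methyldeca-2,4-dien-2-yl]dihydrofuran-2(3H)-one | CCCC[C@@H](C)/C=C/C=C(\C)[C@H]1OC(=O)[C@@H](/C=C(C)/C=C/[C@H](O)[C@@H](C)C(C)=O)[C@@H]1C | target

## Step count and least certain steps

Total: 16 steps. Longest linear sequence: 10 steps (steps 7 to 14, then 15 and 16, from 13 to 28). The butenolide branch is 8 steps (steps 1 to 6, then 15 and 16).

Step 15 (key step).
- Most likely failure: transfer of a copper-bound methyl group to the alkenylpalladium intermediate in competition with the hindered zinc enolate, if the filtration does not remove all methylcopper. This would consume the bromide as a methylated diene.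
- Second failure: proton exchange between the more acidic product and unreacted enolate, which would stall conversion, scramble C3 or move C1″=C2″ into conjugation.
- Third failure: SN2′ opening or γ-deprotonation of the butenolide if the 1,4-addition is slow.
- Fallback: the two bond formations are separated. Starting from 12, Me2CuLi followed by aqueous NH4Cl gives, after removal of all copper, (4S,5S)-4-methyl-5-[(2E,4E,6R)-6-methyldeca-2,4-dien-2-yl]dihydrofuran-2(3H)-one F1. F1 is deprotonated with LiN(SiMe3)2 at −78 °C and moved to zinc with ZnCl2, which returns to the route at copper-free 26. Coupling with 24 then proceeds as in step 15. A C3 epimer mixture would be equilibrated to the trans isomer with a catalytic amidine base.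

Step 5.
- Most likely failure: poor enantioface discrimination or slow addition, because the doubly conjugated, α-branched aldehyde is a weak electrophile; the sense of induction also rests on an assumption.
- Fallback: the stereocentre is set by reduction instead of addition. From 7 and 8, the lithium acetylide of 8 (LiN(SiMe3)2, THF, −78 °C) adds to 7 to give methyl (5E,7E,9R)-4-hydroxy-5,9-dimethyltrideca-5,7-dien-2-ynoate as a mixture of C4 epimers F2. MnO2 oxidises F2 to methyl (5E,7E,9R)-5,9-dimethyl-4-oxotrideca-5,7-dien-2-ynoate F3. Corey–Bakshi–Shibata reduction then returns to 10, using catecholborane at −78 °C and the (R)-oxazaborolidine, chosen on the model in which the alkynyl group is the small substituent.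

Step 6.
- Most likely failure: over-reduction of the alkyne or partial saturation or isomerisation of the diene on the palladium surface; ionisation of the doubly allylic carbinol could occur if the lactonisation needed more acid.
- Fallback: from 10, the hydrogenation is replaced by electron-transfer reduction with activated zinc (Zn/Cu/Ag couple, aqueous methanol; Boland reduction). This reduces only the conjugated alkyne and gives 11, which closes to 12.

Step 14.
- Most likely failure: loss of silanol or epimerisation at C6″ through an enol ether while the oxocarbenium ion waits for the second methoxy group; the α-branched ketone may also convert incompletely.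
- Fallback: the ketal is omitted. From 23, the free ketone is coupled with 26 under the conditions of step 15, since zinc enolates are known to tolerate enolisable ketones. This gives (3S,4S,5S)-3-[(1E,3E,5S,6R)-2,6-dimethyl-7-oxo-5-(triethylsilyloxy)octa-1,3-dien-1-yl]-4-methyl-5-[(2E,4E,6R)-6-methyldeca-2,4-dien-2-yl]dihydrofuran-2(3H)-one F4. F4 is desilylated with AcOH/THF/H2O and returns at 28.

Step 16.
- Most likely failure: ionisation of the dienylic C5″–O bond, or dehydration of the β-hydroxy ketone to a trienone, during the slower of the two cleavages, which is the silyl ether.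
- Fallback: the two groups are removed by different mechanisms. From 27, HF·pyridine buffered with pyridine (THF, 0 °C) cleaves the silyl ether through Si–F bond formation and gives (3S,4S,5S)-3-[(1E,3E,5S,6R)-5-hydroxy-7,7-dimethoxy-2,6-dimethylocta-1,3-dien-1-yl]-4-methyl-5-[(2E,4E,6R)-6-methyldeca-2,4-dien-2-yl]dihydrofuran-2(3H)-one F5. The ketal of F5 is then hydrolysed with PPTS in wet acetone at 0 °C, returning at 28.

## Further compounds

F1 | step 15 | (4S,5S)-4-methyl-5-[(2E,4E,6R)-6-methyldeca-2,4-dien-2-yl]dihydrofuran-2(3H)-one | CCCC[C@@H](C)/C=C/C=C(\C)[C@H]1OC(=O)C[C@@H]1C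
F2 | step 5 | methyl (5E,7E,9R)-4-hydroxy-5,9-dimethyltrideca-5,7-dien-2-ynoate, mixture of C4 epimers | CCCC[C@@H](C)/C=C/C=C(\C)C(O)C#CC(=O)OC
F3 | step 5 | methyl (5E,7E,9R)-5,9-dimethyl-4-oxotrideca-5,7-dien-2-ynoate | CCCC[C@@H](C)/C=C/C=C(\C)C(=O)C#CC(=O)OC
F0 | step 6 | none | none
F4 | step 14 | (3S,4S,5S)-3-[(1E,3E,5S,6R)-2,6-dimethyl-7-oxo-5-(triethylsilyloxy)octa-1,3-dien-1-yl]-4-methyl-5-[(2E,4E,6R)-6-methyldeca-2,4-dien-2-yl]dihydrofuran-2(3H)-one | CCCC[C@@H](C)/C=C/C=C(\C)[C@H]1OC(=O)[C@@H](/C=C(C)/C=C/[C@H](O[Si](CC)(CC)CC)[C@@H](C)C(C)=O)[C@@H]1C
F5 | step 16 | (3S,4S,5S)-3-[(1E,3E,5S,6R)-5-hydroxy-7,7-dimethoxy-2,6-dimethylocta-1,3-dien-1-yl]-4-methyl-5-[(2E,4E,6R)-6-methyldeca-2,4-dien-2-yl]dihydrofuran-2(3H)-one | CCCC[C@@H](C)/C=C/C=C(\C)[C@H]1OC(=O)[C@@H](/C=C(C)/C=C/[C@H](O)[C@@H](C)C(C)(OC)OC)[C@@H]1C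
A1 | alternative 1 | (R,E)-1-propenyl p-tolyl sulfoxide | C/C=C/[S@@](=O)c1ccc(C)cc1
A2 | alternative 1 | dichloroketene | ClC(Cl)=C=O
A3 | alternative 1 | (4R,5R)-3,3-dichloro-4-methyl-5-(p-tolylthio)dihydrofuran-2(3H)-one (trans) | Cc1ccc(S[C@H]2OC(=O)C(Cl)(Cl)[C@@H]2C)cc1
A4 | alternative 2 | (S,Z)-1-(tert-butyldimethylsilyloxy)pent-3-en-2-ol | C/C=C\[C@H](O)CO[Si](C)(C)C(C)(C)C
A5 | alternative 2 | acetonitrile oxide | CC#[N+][O-]
A6 | alternative 2 | (4S,5R)-5-[(R)-2-(tert-butyldimethylsilyloxy)-1-hydroxyethyl]-3,4-dimethyl-4,5-dihydroisoxazole (cis) | CC1=NO[C@@H]([C@H](O)CO[Si](C)(C)C(C)(C)C)[C@H]1C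
A7 | alternative 3 | open-chain precursor, icosa-5,7,12,14-tetraen-2-one numbering: 4-(tert-butyldimethylsilyloxy)-11-hydroxy-9-(methoxycarbonyloxy)-3,7,10,12,16-pentamethyl, configuration as in the SMILES (C9, the future C3, drawn for net inversion) | CCCC[C@@H](C)/C=C/C=C(\C)[C@@H](O)[C@@H](C)[C@H](OC(=O)OC)/C=C(C)/C=C/[C@H](O[Si](C)(C)C(C)(C)C)[C@@H](C)C(C)=O
A8 | alternative 3 | carbon monoxide | [C-]#[O+]
A9 | alternative 3 | tert-butyldimethylsilyl ether of the target, (3S,4S,5S)-3-[(1E,3E,5S,6R)-5-(tert-butyldimethylsilyloxy)-2,6-dimethyl-7-oxoocta-1,3-dien-1-yl]-4-methyl-5-[(2E,4E,6R)-6-methyldeca-2,4-dien-2-yl]dihydrofuran-2(3H)-one | CCCC[C@@H](C)/C=C/C=C(\C)[C@H]1OC(=O)[C@@H](/C=C(C)/C=C/[C@H](O[Si](C)(C)C(C)(C)C)[C@@H](C)C(C)=O)[C@@H]1C
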